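**Assumption:** the target SMILES is read as the syn diol (3S,5R)-1-(4-hydroxy-3-methoxyphenyl)tetradecane-3,5-diol (chain numbered C1 = benzylic carbon to C14), and the phenol is carried as its benzyl ether.

## Retrosynthetic overview

1. Target 11 ⇐ benzyl ether/acetonide 9 by one-pot hydrogenolysis and acetonide hydrolysis.
2. C1–aryl bond: light-driven nickel deoxygenative arylation of primary alcohol 6 with aryl bromide 7.
3. 6 ⇐ tert-butyl ester 5 (LiAlH4); C6–C7 bond: paired-electrolysis nickel deoxygenative alkylation of alcohol 1 with 1-bromooctane 3 (new method).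
4. Both stereocenters are bought in acetonide 1, a bulk statin side-chain building block; its CH2OH carbon becomes C6 and its ester carbon becomes C1.
5. No ring is formed: the arene and the 1,3-dioxane are bought, and the dioxane is opened in the last step.

Abbreviations: dtbbpy = 4,4′-di-tert-butyl-2,2′-bipyridine; ppy = 2-phenylpyridinato; dme = 1,2-dimethoxyethane; RVC = reticulated vitreous carbon.

## Route

**Step 1**
Reactants: 1 tert-butyl 2-[(4R,6S)-6-(hydroxymethyl)-2,2-dimethyl-1,3-dioxan-4-yl]acetate; 2 5,7-di-tert-butyl-3-phenyl-1,3-benzoxazol-3-ium tetrafluoroborate; 3 1-bromooctane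
Product: 5 tert-butyl 2-[(4R,6R)-2,2-dimethyl-6-nonyl-1,3-dioxan-4-yl]acetate, via 2-alkoxybenzoxazoline adduct 4 (not isolated)
Conditions: 2 (1.1 equiv), pyridine, MTBE, rt, 15 min; then 3 (3 equiv), NiBr2·dme (10 mol%), dtbbpy (12 mol%), quinuclidine (1.5 equiv), nBu4NPF6, DMA, undivided cell, RVC anode and RVC cathode, 4 mA constant current, 2.5 F/mol, rt
Reagents that add atoms: none
Why: Proposed new method: a paired-electrolysis, nickel-catalysed deoxygenative alkyl–alkyl coupling in which the anode oxidises the electron-rich N-aryl benzoxazoline adduct 4 (directly or through anodically formed quinuclidine radical cation), loss of the C2 proton and β-scission then release the exocyclic primary radical and the benzoxazolone, while the cathode reduces divalent nickel to low-valent nickel that takes up 1-bromooctane, the octylnickel species traps the radical and trivalent nickel reductively eliminates the C6–C7 bond without touching either ring stereocenter; the closest known reaction type is the light-driven NHC-mediated deoxygenative cross-coupling of alcohols with alkyl bromides under nickel catalysis, here driven by the two electrodes as in paired-electrolysis nickel couplings of anodically generated alkyl radicals.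

**Step 2**
Reactants: 5 tert-butyl 2-[(4R,6R)-2,2-dimethyl-6-nonyl-1,3-dioxan-4-yl]acetate
Product: 6 2-[(4S,6R)-2,2-dimethyl-6-nonyl-1,3-dioxan-4-yl]ethan-1-ol
Conditions: LiAlH4 (1.5 equiv), THF, 0 °C to rt; H2O/NaOH work-up
Reagents that add atoms: none
Why: Hydride reduction of the tert-butyl ester to the primary alcohol by LiAlH4 leaves the acetonide and both stereocenters untouched (the descriptor at C4 changes from R to S only through a priority change).

**Step 3**
Reactants: 6 2-[(4S,6R)-2,2-dimethyl-6-nonyl-1,3-dioxan-4-yl]ethan-1-ol; 2 5,7-di-tert-butyl-3-phenyl-1,3-benzoxazol-3-ium tetrafluoroborate; 7 1-(benzyloxy)-4-bromo-2-methoxybenzene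
Product: 9 (4S,6R)-4-{2-[4-(benzyloxy)-3-methoxyphenyl]ethyl}-2,2-dimethyl-6-nonyl-1,3-dioxane, via 2-alkoxybenzoxazoline adduct 8 (not isolated)
Conditions: 2 (1.2 equiv), pyridine, MTBE, rt, 15 min; then 7 (1.5 equiv), [Ir(ppy)2(dtbbpy)]PF6 (1.5 mol%), NiBr2·dtbbpy (5 mol%), quinuclidine (1.75 equiv), DMA/MTBE, 450 nm LEDs, rt
Reagents that add atoms: none
Why: Nickel metallaphotoredox deoxygenative arylation of an NHC-activated primary alcohol: the excited iridium photocatalyst oxidises adduct 8, deprotonation and β-scission give the primary C1 radical, and the arylnickel bromide formed from 7 captures it and couples by reductive elimination from trivalent nickel, with no stereocenter involved and the acetonide and benzyl ether inert.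

**Step 4**
Reactants: 9 (4S,6R)-4-{2-[4-(benzyloxy)-3-methoxyphenyl]ethyl}-2,2-dimethyl-6-nonyl-1,3-dioxane
Product: 11 (3S,5R)-1-(4-hydroxy-3-methoxyphenyl)tetradecane-3,5-diol, via debenzylated acetonide phenol 10 (not isolated)
Conditions: H2 (1 atm), Pd/C (10 wt% palladium on carbon), MeOH, rt; then 1 M aq. HCl, rt
Reagents that add atoms: none
Why: Palladium-catalysed hydrogenolysis of the aryl benzyl ether followed by acid-catalysed acetonide hydrolysis frees the phenol and the syn-1,3-diol without touching C3 or C5.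

## Compound list

1 | tert-butyl 2-[(4R,6S)-6-(hydroxymethyl)-2,2-dimethyl-1,3-dioxan-4-yl]acetate | OC[C@@H]1C[C@H](CC(=O)OC(C)(C)C)OC(C)(C)O1 | starting material
2 | 5,7-di-tert-butyl-3-phenyl-1,3-benzoxazol-3-ium tetrafluoroborate | CC(C)(C)c1cc2[n+](-c3ccccc3)coc2c(C(C)(C)C)c1.F[B-](F)(F)F | starting material
3 | 1-bromooctane | CCCCCCCCBr | starting material
4 | tert-butyl 2-[(4R,6S)-6-{[(5,7-di-tert-butyl-3-phenyl-2,3-dihydro-1,3-benzoxazol-2-yl)oxy]methyl}-2,2-dimethyl-1,3-dioxan-4-yl]acetate (both epimers at the benzoxazoline carbon) | CC(C)(C)c1cc(C(C)(C)C)c2OC(OC[C@@H]3C[C@H](CC(=O)OC(C)(C)C)OC(C)(C)O3)N(c4ccccc4)c2c1 | intermediate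
5 | tert-butyl 2-[(4R,6R)-2,2-dimethyl-6-nonyl-1,3-dioxan-4-yl]acetate | CCCCCCCCC[C@@H]1C[C@H](CC(=O)OC(C)(C)C)OC(C)(C)O1 | intermediate
6 | 2-[(4S,6R)-2,2-dimethyl-6-nonyl-1,3-dioxan-4-yl]ethan-1-ol | CCCCCCCCC[C@@H]1C[C@H](CCO)OC(C)(C)O1 | intermediate
7 | 1-(benzyloxy)-4-bromo-2-methoxybenzene | COc1cc(Br)ccc1OCc1ccccc1 | starting material
8 | 5,7-di-tert-butyl-2-{2-[(4S,6R)-2,2-dimethyl-6-nonyl-1,3-dioxan-4-yl]ethoxy}-3-phenyl-2,3-dihydro-1,3-benzoxazole (both epimers at the benzoxazoline carbon) | CCCCCCCCC[C@@H]1C[C@H](CCOC2Oc3c(C(C)(C)C)cc(C(C)(C)C)cc3N2c4ccccc4)OC(C)(C)O1 | intermediate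
9 | (4S,6R)-4-{2-[4-(benzyloxy)-3-methoxyphenyl]ethyl}-2,2-dimethyl-6-nonyl-1,3-dioxane | CCCCCCCCC[C@@H]1C[C@H](CCc2ccc(OCc3ccccc3)c(OC)c2)OC(C)(C)O1 | intermediate
10 | 4-{2-[(4S,6R)-2,2-dimethyl-6-nonyl-1,3-dioxan-4-yl]ethyl}-2-methoxyphenol | CCCCCCCCC[C@@H]1C[C@H](CCc2ccc(O)c(OC)c2)OC(C)(C)O1 | intermediate
11 | (3S,5R)-1-(4-hydroxy-3-methoxyphenyl)tetradecane-3,5-diol | CCCCCCCCC[C@@H](O)C[C@@H](O)CCc1ccc(O)c(OC)c1 | target

## Step count and risks

Total step count: 4. Longest linear sequence: 4 steps (1 → 5 → 6 → 9 → 11).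

**Step 1 (the proposed new method).** The risks are statistical alkyl–alkyl mixtures (hexadecane, dimer of the radical from 1), anodic interception of the octylnickel species and cathodic proton reduction. The fallback uses known chemistry, sets out from 1 and comes back at 5. Parikh–Doering oxidation of 1 (SO3·pyridine, DMSO, iPr2NEt, CH2Cl2, 0 °C) gives tert-butyl 2-[(4R,6S)-6-formyl-2,2-dimethyl-1,3-dioxan-4-yl]acetate F1. Wittig olefination with the salt-free ylide from octyltriphenylphosphonium bromide and NaN(SiMe3)2 (THF, −78 °C to rt) gives tert-butyl 2-[(4R,6S)-2,2-dimethyl-6-[(1Z)-non-1-en-1-yl]-1,3-dioxan-4-yl]acetate F2. Hydrogenation (H2, Pd/C, EtOAc) then saturates the alkene to give 5.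

**Step 3.** The risks are slow oxidative addition of the electron-rich aryl bromide to low-valent nickel and reduction of the C1 radical to the simple deoxygenated alkane. The fallback sets out from 6 and comes back at 9. Appel iodination (I2, PPh3, imidazole, CH2Cl2, 0 °C) gives (4R,6R)-4-(2-iodoethyl)-2,2-dimethyl-6-nonyl-1,3-dioxane F3. Zinc insertion (Zn dust, LiCl, THF, 40 °C) gives {2-[(4R,6R)-2,2-dimethyl-6-nonyl-1,3-dioxan-4-yl]ethyl}zinc iodide F4, used in solution. Negishi coupling of this solution with 7 (Pd(OAc)2, SPhos, THF, rt) gives 9.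

**Step 4.** The risk is a stalled hydrogenolysis (palladium poisoned by traces of nickel or amine from step 3) or incomplete acetal cleavage in the one-pot sequence. The fallback avoids hydrogenation by an all-acetal protecting scheme; it sets out from 6 and comes back at 11. Commercial 4-bromo-2-methoxyphenol is protected (chloromethyl methyl ether, iPr2NEt, CH2Cl2) as 4-bromo-2-methoxy-1-(methoxymethoxy)benzene F5. Compound 6 is coupled with it under the step 3 conditions (through adduct 8) to give (4S,6R)-4-{2-[3-methoxy-4-(methoxymethoxy)phenyl]ethyl}-2,2-dimethyl-6-nonyl-1,3-dioxane F6. A single acidolysis (HCl in MeOH, rt) then removes both acetals to give 11.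

## Further compounds

F1 | step 1 | tert-butyl 2-[(4R,6S)-6-formyl-2,2-dimethyl-1,3-dioxan-4-yl]acetate | O=C[C@@H]1C[C@H](CC(=O)OC(C)(C)C)OC(C)(C)O1
F2 | step 1 | tert-butyl 2-[(4R,6S)-2,2-dimethyl-6-[(1Z)-non-1-en-1-yl]-1,3-dioxan-4-yl]acetate | CCCCCCC/C=C\[C@@H]1C[C@H](CC(=O)OC(C)(C)C)OC(C)(C)O1
F3 | step 3 | (4R,6R)-4-(2-iodoethyl)-2,2-dimethyl-6-nonyl-1,3-dioxane | CCCCCCCCC[C@@H]1C[C@H](CCI)OC(C)(C)O1
F4 | step 3 | {2-[(4R,6R)-2,2-dimethyl-6-nonyl-1,3-dioxan-4-yl]ethyl}zinc iodide | CCCCCCCCC[C@@H]1C[C@H](CC[Zn]I)OC(C)(C)O1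
F5 | step 4 | 4-bromo-2-methoxy-1-(methoxymethoxy)benzene | COCOc1ccc(Br)cc1OC
F6 | step 4 | (4S,6R)-4-{2-[3-methoxy-4-(methoxymethoxy)phenyl]ethyl}-2,2-dimethyl-6-nonyl-1,3-dioxane | CCCCCCCCC[C@@H]1C[C@H](CCc2ccc(OCOC)c(OC)c2)OC(C)(C)O1
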